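In percent of the starting material charged, here is the quick number you asked for and the reckoning behind it, because our choice of option differs from your forecast.

in all of them: starting material 0.050 M

| run | partner | remark | time |
|---|---|---|---|
| noon | 0.70 equiv | the very flask that is asked about, followed so far |  |
| winter | 0.47 equiv | run made earlier |  |
| flask | 0.700 equiv |  | 1.0 h |

| run | time / min | target / % |
|---|---|---|
| noon | 6.00 | 13.9 |
| noon | 12.0 | 17.4 |
| noon | 20.0 | 16.7 |
| noon | 25.0 | 16.0 |
| noon | 30.0 | 15.4 |
| noon | 40.0 | 18.3 |
| winter | 0.250 | 2.3 |
| winter | 0.417 | 2.9 |
| winter | 0.667 | 4.6 |
| winter | 1.00 | 2.9 |
| winter | 2.00 | 7.0 |
| winter | 3.00 | 9.3 |

(readings scatter by 1 percentage point)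

- what is taken out of target is counted as made
- additions bring no volume worth counting

- ochre: at 1.0 h add partner, 100% of the amount charged, then wait 1.0 h
- teal: at 1.0 h add starting material, 50.0% of the amount charged, then wait 1.0 h
- grey: change nothing and wait 1.0 h more
- violet: at 1.0 h take out 90% of the target then present, then wait 1.0 h

- target, in percent of the starting material first charged, at 1.0 h
- which option adds most target ("none" when 2 percentage points or less is all one gets) (ochre / teal / grey / violet / none)
- target present, with what was taken out counted in, in percent of the starting material first charged, after ochre
- target present, with what was taken out counted in, in percent of the starting material first charged, after teal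

The noon run, which is this flask followed so far, shows no steady trend from 12.0 min to 40.0 min. Those readings average 16.8%, so that is our number for 1.0 h.

Now ask what the end state must be. The flask holds 0.70 equiv of partner against one equivalent of starting material, so we take partner as the limiting reagent, with each partner consuming one starting material. Dividing that average by the partner gives s = 23.9%, our reading of the target made per starting material consumed, or selectivity. The readings of the winter run end at 3.00 min with 9.3%, below the 11.3% that this reckoning expects as its end, so they do not test it.

Ochre brings the partner to 1.40 equiv, more than the starting material charged. On our reckoning the whole charge is then consumed and gives 23.9%, a gain of 7.1 percentage points. Teal, grey and violet bring no partner, so we expect each to stay at the plateau. The reading to take is free starting material, which on this reckoning should stall near 30.0%.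

Your forecast gives 16.8% now, chooses teal, and puts ochre at 17.5% and teal at 24.5%, on the ground that “partner seems not to control rate or ceiling”. We agree on the first number and differ on the rest.

    starting material + partner → target (k = 2.41 /M/min)
    starting material + partner → intermediate A (k = 6.62 /M/min)
    partner + intermediate B → side product B (k = 8.78 /M/min)
    starting material + partner → side product A (k = 0.827 /M/min)
    intermediate A → intermediate B (k = 0.0354 /min)

The flask gives 16.4% at 1.0 h, and ochre is best, reaching 23.7% with a gain of 7.3 points, while teal stays at 16.4%. At 60.0 min the flask has 0% of its partner and 32.9% of its starting material left. A neighbour charged with 2.80 equiv of partner has 0% starting material left at 60.0 min; s times its consumed charge is 23.9%, and that neighbour holds 24.4% target.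

All runs come from a simulation for an exercise, noise included.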